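**Retrosynthetic overview**
- The target comes from diphenol 19 by O4'-methylation and desilylation. 19 comes from the (S)-bis(1,1-dimethylallyl) ether 17 by a twofold aromatic Claisen rearrangement. The strategy rests on C6 of ring A being the only unsubstituted ortho carbon of O5 (the other is the ring-fusion carbon C4a), and C5' of ring B being the only unsubstituted ortho carbon of O4' (the other, C3', carries oxygen).
- 17 comes from the cis-(3S,4S)-isoflavan-4-ol 16 by oxidation. 16 comes from isoflavone 14 by asymmetric transfer hydrogenation with dynamic kinetic resolution, which sets C3. 14 comes from bis(propargyl) ether 13 by semi-hydrogenation.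
- 13 comes from isoflavone 9 by work on ring B: O4' propargylation, Baeyer–Villiger conversion of the 3'-formyl group into the 3'-oxygen, then silylation. 9 comes from 3-iodochromone 6 and boronate 8 by Suzuki coupling.
- Ring order: ring A is bought as phloroacetophenone 1, ring C is closed by enaminone iodocyclisation, ring B is attached by cross-coupling. The key step closes no ring.

Key step: step 13

Assumption: RuCl[(S,S)-TsDPEN](p-cymene) is taken to reduce C4 in the sense known for 4-chromanone (S alcohol); if the sense proved opposite, the (R,R)-complex would be used.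

**Route**

Step 1
Reactants: 1 2,4,6-trihydroxyacetophenone
Product: 2 1-[2,6-dihydroxy-4-(triisopropylsilyloxy)phenyl]ethanone
Conditions: TIPSCl (1.05 equiv), imidazole, DMF, 0 °C
Reagents that add atoms: chlorotriisopropylsilane, CC(C)[Si](Cl)(C(C)C)C(C)C
Why: Regioselective phenol silylation: the 4-hydroxyl is the only one not hydrogen-bonded to the acetyl carbonyl and is the most acidic, so one equivalent of the bulky chlorosilane should take it alone, and the robust TIPS group is chosen because O7 must later survive DBU and aqueous carbonate.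

Step 2
Reactants: 2 1-[2,6-dihydroxy-4-(triisopropylsilyloxy)phenyl]ethanone; 3 3-chloro-3-methylbut-1-yne
Product: 4 1-[2-hydroxy-6-(2-methylbut-3-yn-2-yloxy)-4-(triisopropylsilyloxy)phenyl]ethanone
Conditions: DBU, CuCl2 (1 mol%), MeCN, 0 °C
Reagents that add atoms: none
Why: Copper-catalysed propargylic etherification of a phenol through a copper acetylide-derived electrophile; after one ortho hydroxyl is alkylated the other stays locked in the hydrogen bond to the carbonyl, which should stop the reaction at the mono-ether.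

Step 3
Reactants: 4 1-[2-hydroxy-6-(2-methylbut-3-yn-2-yloxy)-4-(triisopropylsilyloxy)phenyl]ethanone
Product: 5 (E)-3-(dimethylamino)-1-[2-hydroxy-6-(2-methylbut-3-yn-2-yloxy)-4-(triisopropylsilyloxy)phenyl]prop-2-en-1-one
Conditions: Me2NCH(OMe)2, PhMe, 80 °C
Reagents that add atoms: N,N-dimethylformamide dimethyl acetal, COC(OC)N(C)C
Why: Enaminone formation by condensation of the methyl ketone with the amide acetal adds the carbon that becomes C2, at a temperature well below that at which aryl propargyl ethers rearrange.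

Step 4
Reactants: 5 (E)-3-(dimethylamino)-1-[2-hydroxy-6-(2-methylbut-3-yn-2-yloxy)-4-(triisopropylsilyloxy)phenyl]prop-2-en-1-one
Product: 6 3-iodo-5-(2-methylbut-3-yn-2-yloxy)-7-(triisopropylsilyloxy)-4H-chromen-4-one
Conditions: I2 (1.1 equiv), pyridine, CHCl3, rt
Reagents that add atoms: iodine, II
Why: Iodocyclisation of an ortho-hydroxyaryl enaminone: iodination of the enaminone α-carbon, attack of the phenol on the iminium carbon and loss of dimethylamine close ring C as the 3-iodochromone.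

Step 5
Reactants: 7 5-bromo-2-hydroxybenzaldehyde
Product: 8 2-hydroxy-5-(4,4,5,5-tetramethyl-1,3,2-dioxaborolan-2-yl)benzaldehyde
Conditions: B2pin2, Pd(dppf)Cl2 (3 mol%), KOAc, 1,4-dioxane, 85 °C
Reagents that add atoms: bis(pinacolato)diboron, CC1(C)OB(OC1(C)C)B1OC(C)(C)C(C)(C)O1
Why: Miyaura borylation of the aryl bromide; the weak acetate base leaves the phenol and the aldehyde untouched, and no alkyne is yet present in this fragment.

Step 6
Reactants: 6 3-iodo-5-(2-methylbut-3-yn-2-yloxy)-7-(triisopropylsilyloxy)-4H-chromen-4-one; 8 2-hydroxy-5-(4,4,5,5-tetramethyl-1,3,2-dioxaborolan-2-yl)benzaldehyde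
Product: 9 2-hydroxy-5-[5-(2-methylbut-3-yn-2-yloxy)-4-oxo-7-(triisopropylsilyloxy)-4H-chromen-3-yl]benzaldehyde
Conditions: Pd(dppf)Cl2 (5 mol%), Na2CO3 (2 M aq.), DME, 50 °C
Reagents that add atoms: none
Why: Suzuki–Miyaura coupling of the reactive 3-iodochromone with the arylboronate forms the C3–C1' bond at mild temperature, where the terminal alkyne (no copper, no amine) and the TIPS ether should remain spectators.

Step 7
Reactants: 9 2-hydroxy-5-[5-(2-methylbut-3-yn-2-yloxy)-4-oxo-7-(triisopropylsilyloxy)-4H-chromen-3-yl]benzaldehyde; 3 3-chloro-3-methylbut-1-yne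
Product: 10 2-(2-methylbut-3-yn-2-yloxy)-5-[5-(2-methylbut-3-yn-2-yloxy)-4-oxo-7-(triisopropylsilyloxy)-4H-chromen-3-yl]benzaldehyde
Conditions: DBU, CuCl2 (1 mol%), MeCN, 0 °C to rt
Reagents that add atoms: none
Why: The same copper-catalysed propargylic etherification on the only free hydroxyl; this oxygen is para to C1' and therefore is O4', so the ring B pattern is fixed by the bought salicylaldehyde and no catechol has to be differentiated.

Step 8
Reactants: 10 2-(2-methylbut-3-yn-2-yloxy)-5-[5-(2-methylbut-3-yn-2-yloxy)-4-oxo-7-(triisopropylsilyloxy)-4H-chromen-3-yl]benzaldehyde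
Product: 12 3-[3-hydroxy-4-(2-methylbut-3-yn-2-yloxy)phenyl]-5-(2-methylbut-3-yn-2-yloxy)-7-(triisopropylsilyloxy)-4H-chromen-4-one, via aryl formate 11 (not isolated)
Conditions: mCPBA, CH2Cl2, 0 °C to rt; then Et3N, MeOH, 0 °C
Reagents that add atoms: 3-chloroperoxybenzoic acid, OOC(=O)c1cccc(Cl)c1
Why: Baeyer–Villiger (Dakin-type) oxidation: the electron-rich aryl group ortho to an alkoxy substituent migrates to give the aryl formate, which mild methanolysis cleaves to the 3'-phenol, while the alkynes and the electron-poor pyranone double bond are inert to the peracid.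

Step 9
Reactants: 12 3-[3-hydroxy-4-(2-methylbut-3-yn-2-yloxy)phenyl]-5-(2-methylbut-3-yn-2-yloxy)-7-(triisopropylsilyloxy)-4H-chromen-4-one
Product: 13 3-[3-(tert-butyldimethylsilyloxy)-4-(2-methylbut-3-yn-2-yloxy)phenyl]-5-(2-methylbut-3-yn-2-yloxy)-7-(triisopropylsilyloxy)-4H-chromen-4-one
Conditions: TBSCl, imidazole, DMF, rt
Reagents that add atoms: tert-butylchlorodimethylsilane, CC(C)(C)[Si](C)(C)Cl
Why: Standard phenol silylation of the single free hydroxyl, placed after the O4' alkylation so that no silyl shift between neighbouring catechol oxygens under base can scramble ring B.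

Step 10
Reactants: 13 3-[3-(tert-butyldimethylsilyloxy)-4-(2-methylbut-3-yn-2-yloxy)phenyl]-5-(2-methylbut-3-yn-2-yloxy)-7-(triisopropylsilyloxy)-4H-chromen-4-one
Product: 14 3-[3-(tert-butyldimethylsilyloxy)-4-(2-methylbut-3-en-2-yloxy)phenyl]-5-(2-methylbut-3-en-2-yloxy)-7-(triisopropylsilyloxy)-4H-chromen-4-one
Conditions: H2 (1 atm), Pd/CaCO3 poisoned with Pb(OAc)2, quinoline, EtOAc, rt
Reagents that add atoms: none
Why: Lindlar semi-hydrogenation reduces both terminal alkynes to vinyl groups and stops there; the conjugated pyranone double bond is not reduced on the poisoned catalyst, and removing the alkynes here keeps them away from the ruthenium hydride of the next step.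

Step 11
Reactants: 14 3-[3-(tert-butyldimethylsilyloxy)-4-(2-methylbut-3-en-2-yloxy)phenyl]-5-(2-methylbut-3-en-2-yloxy)-7-(triisopropylsilyloxy)-4H-chromen-4-one
Product: 16 (3S,4S)-3-[3-(tert-butyldimethylsilyloxy)-4-(2-methylbut-3-en-2-yloxy)phenyl]-5-(2-methylbut-3-en-2-yloxy)-7-(triisopropylsilyloxy)chroman-4-ol, via racemic isoflavanone 15 (not isolated)
Conditions: RuCl[(S,S)-TsDPEN](p-cymene) (5 mol%), HCO2H/Et3N (1:5), EtOAc, 35 °C
Reagents that add atoms: none
Why: Noyori–Ikariya asymmetric transfer hydrogenation of an isoflavone: the ruthenium hydride first reduces C2=C3, the isoflavanone racemises at C3 through its enol in the amine-rich medium, and the (S,S)-catalyst reduces the matched enantiomer on the C4 face anti to the aryl group, so 4S is set by the catalyst and 3S by dynamic kinetic resolution (cis product), while the excess amine keeps the acid-labile tertiary allyl ethers away from free formic acid.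

Step 12
Reactants: 16 (3S,4S)-3-[3-(tert-butyldimethylsilyloxy)-4-(2-methylbut-3-en-2-yloxy)phenyl]-5-(2-methylbut-3-en-2-yloxy)-7-(triisopropylsilyloxy)chroman-4-ol
Product: 17 (3S)-3-[3-(tert-butyldimethylsilyloxy)-4-(2-methylbut-3-en-2-yloxy)phenyl]-5-(2-methylbut-3-en-2-yloxy)-7-(triisopropylsilyloxy)chroman-4-one
Conditions: Dess–Martin periodinane, NaHCO3, CH2Cl2, 0 °C
Reagents that add atoms: none
Why: Dess–Martin oxidation of the benzylic alcohol under solid bicarbonate buffer returns the ketone without acid or soluble base, so the C3 configuration from step 11 should be carried over unchanged.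

Step 13
Reactants: 17 (3S)-3-[3-(tert-butyldimethylsilyloxy)-4-(2-methylbut-3-en-2-yloxy)phenyl]-5-(2-methylbut-3-en-2-yloxy)-7-(triisopropylsilyloxy)chroman-4-one
Product: 19 (3S)-3-[3-(tert-butyldimethylsilyloxy)-4-hydroxy-5-(3-methylbut-2-enyl)phenyl]-5-hydroxy-6-(3-methylbut-2-enyl)-7-(triisopropylsilyloxy)chroman-4-one, via ring A mono-Claisen phenol 18 (not isolated)
Conditions: degassed PhMe (0.02 M), 110 °C, sealed tube
Reagents that add atoms: none
Why: Each aryl 1,1-dimethylallyl ether undergoes a concerted chair-like [3,3]-sigmatropic shift (aromatic Claisen rearrangement) in which the vinyl CH2 terminus bonds to the ortho ring carbon as the O–C(CH3)2 bond breaks, so the allyl unit is inverted and arrives as a linear prenyl group, and tautomerisation of the ortho-dienone restores the phenol. This is the established rearrangement of aryl 1,1-dimethylallyl ethers to ortho-prenylphenols, run here twice in one molecule, with the ring A ether expected to move first because of compression against the C4 carbonyl. No ring is closed and no stereocentre is created; the two new bonds are C6–CH2 and C5'–CH2. Regiocontrol lies in the substrate: the ortho carbons of O5 are C4a (ring fusion) and C6, those of O4' are C3' (oxygenated) and C5', so only shifts to C6 and C5' can re-aromatise, and enolisation of the C6 dienone, helped by the new O5–H to C4 carbonyl hydrogen bond, should outrun a Cope shift on to C8. The step also needs C3 to keep its configuration and the tertiary ethers not to ionise; neutral, non-polar toluene free of acid and base, at the lowest temperature that gives turnover, is meant to secure both.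

Step 14
Reactants: 19 (3S)-3-[3-(tert-butyldimethylsilyloxy)-4-hydroxy-5-(3-methylbut-2-enyl)phenyl]-5-hydroxy-6-(3-methylbut-2-enyl)-7-(triisopropylsilyloxy)chroman-4-one
Product: 20 (3S)-3-[3-(tert-butyldimethylsilyloxy)-4-methoxy-5-(3-methylbut-2-enyl)phenyl]-5-hydroxy-6-(3-methylbut-2-enyl)-7-(triisopropylsilyloxy)chroman-4-one
Conditions: CH2N2 (Et2O solution), Et2O/MeOH 9:1, 0 °C
Reagents that add atoms: diazomethane, C=[N+]=[N-]
Why: Diazomethane O-methylation of a phenol needs no base: O4'–H is the only free non-chelated hydroxyl, O5–H is held in the hydrogen bond to the C4 carbonyl and should not react, and the absence of base protects C3 and prevents a silyl shift from O3' to O4'.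

Step 15
Reactants: 20 (3S)-3-[3-(tert-butyldimethylsilyloxy)-4-methoxy-5-(3-methylbut-2-enyl)phenyl]-5-hydroxy-6-(3-methylbut-2-enyl)-7-(triisopropylsilyloxy)chroman-4-one
Product: 21 (3S)-5,7-dihydroxy-3-[3-hydroxy-4-methoxy-5-(3-methylbut-2-enyl)phenyl]-6-(3-methylbut-2-enyl)chroman-4-one
Conditions: Bu4NF/AcOH (1:1), THF, 0 °C
Reagents that add atoms: none
Why: Fluoride-mediated desilylation cleaves both aryl silyl ethers, and the acetic acid buffer protonates the phenoxides at once so that the medium stays near neutral and C3 should not epimerise.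

**Compound list**
1 | 2,4,6-trihydroxyacetophenone | CC(=O)c1c(O)cc(O)cc1O | starting material
2 | 1-[2,6-dihydroxy-4-(triisopropylsilyloxy)phenyl]ethanone | CC(=O)c1c(O)cc(O[Si](C(C)C)(C(C)C)C(C)C)cc1O | intermediate
3 | 3-chloro-3-methylbut-1-yne | C#CC(C)(C)Cl | starting material
4 | 1-[2-hydroxy-6-(2-methylbut-3-yn-2-yloxy)-4-(triisopropylsilyloxy)phenyl]ethanone | CC(=O)c1c(O)cc(O[Si](C(C)C)(C(C)C)C(C)C)cc1OC(C)(C)C#C | intermediate
5 | (E)-3-(dimethylamino)-1-[2-hydroxy-6-(2-methylbut-3-yn-2-yloxy)-4-(triisopropylsilyloxy)phenyl]prop-2-en-1-one | CN(C)/C=C/C(=O)c1c(O)cc(O[Si](C(C)C)(C(C)C)C(C)C)cc1OC(C)(C)C#C | intermediate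
6 | 3-iodo-5-(2-methylbut-3-yn-2-yloxy)-7-(triisopropylsilyloxy)-4H-chromen-4-one | O=c1c(I)coc2cc(O[Si](C(C)C)(C(C)C)C(C)C)cc(OC(C)(C)C#C)c12 | intermediate
7 | 5-bromo-2-hydroxybenzaldehyde | O=Cc1cc(Br)ccc1O | starting material
8 | 2-hydroxy-5-(4,4,5,5-tetramethyl-1,3,2-dioxaborolan-2-yl)benzaldehyde | O=Cc1cc(B2OC(C)(C)C(C)(C)O2)ccc1O | intermediate
9 | 2-hydroxy-5-[5-(2-methylbut-3-yn-2-yloxy)-4-oxo-7-(triisopropylsilyloxy)-4H-chromen-3-yl]benzaldehyde | O=Cc1cc(-c2coc3cc(O[Si](C(C)C)(C(C)C)C(C)C)cc(OC(C)(C)C#C)c3c2=O)ccc1O | intermediate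
10 | 2-(2-methylbut-3-yn-2-yloxy)-5-[5-(2-methylbut-3-yn-2-yloxy)-4-oxo-7-(triisopropylsilyloxy)-4H-chromen-3-yl]benzaldehyde | O=Cc1cc(-c2coc3cc(O[Si](C(C)C)(C(C)C)C(C)C)cc(OC(C)(C)C#C)c3c2=O)ccc1OC(C)(C)C#C | intermediate
11 | 2-(2-methylbut-3-yn-2-yloxy)-5-[5-(2-methylbut-3-yn-2-yloxy)-4-oxo-7-(triisopropylsilyloxy)-4H-chromen-3-yl]phenyl formate | O=COc1cc(-c2coc3cc(O[Si](C(C)C)(C(C)C)C(C)C)cc(OC(C)(C)C#C)c3c2=O)ccc1OC(C)(C)C#C | intermediate (not isolated)
12 | 3-[3-hydroxy-4-(2-methylbut-3-yn-2-yloxy)phenyl]-5-(2-methylbut-3-yn-2-yloxy)-7-(triisopropylsilyloxy)-4H-chromen-4-one | Oc1cc(-c2coc3cc(O[Si](C(C)C)(C(C)C)C(C)C)cc(OC(C)(C)C#C)c3c2=O)ccc1OC(C)(C)C#C | intermediate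
13 | 3-[3-(tert-butyldimethylsilyloxy)-4-(2-methylbut-3-yn-2-yloxy)phenyl]-5-(2-methylbut-3-yn-2-yloxy)-7-(triisopropylsilyloxy)-4H-chromen-4-one | CC(C)(C)[Si](C)(C)Oc1cc(-c2coc3cc(O[Si](C(C)C)(C(C)C)C(C)C)cc(OC(C)(C)C#C)c3c2=O)ccc1OC(C)(C)C#C | intermediate
14 | 3-[3-(tert-butyldimethylsilyloxy)-4-(2-methylbut-3-en-2-yloxy)phenyl]-5-(2-methylbut-3-en-2-yloxy)-7-(triisopropylsilyloxy)-4H-chromen-4-one | CC(C)(C)[Si](C)(C)Oc1cc(-c2coc3cc(O[Si](C(C)C)(C(C)C)C(C)C)cc(OC(C)(C)C=C)c3c2=O)ccc1OC(C)(C)C=C | intermediate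
15 | rac-3-[3-(tert-butyldimethylsilyloxy)-4-(2-methylbut-3-en-2-yloxy)phenyl]-5-(2-methylbut-3-en-2-yloxy)-7-(triisopropylsilyloxy)chroman-4-one | CC(C)(C)[Si](C)(C)Oc1cc(C2COc3cc(O[Si](C(C)C)(C(C)C)C(C)C)cc(OC(C)(C)C=C)c3C2=O)ccc1OC(C)(C)C=C | intermediate (not isolated)
16 | (3S,4S)-3-[3-(tert-butyldimethylsilyloxy)-4-(2-methylbut-3-en-2-yloxy)phenyl]-5-(2-methylbut-3-en-2-yloxy)-7-(triisopropylsilyloxy)chroman-4-ol (cis) | CC(C)(C)[Si](C)(C)Oc1cc([C@H]2COc3cc(O[Si](C(C)C)(C(C)C)C(C)C)cc(OC(C)(C)C=C)c3[C@H]2O)ccc1OC(C)(C)C=C | intermediate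
17 | (3S)-3-[3-(tert-butyldimethylsilyloxy)-4-(2-methylbut-3-en-2-yloxy)phenyl]-5-(2-methylbut-3-en-2-yloxy)-7-(triisopropylsilyloxy)chroman-4-one | CC(C)(C)[Si](C)(C)Oc1cc([C@H]2COc3cc(O[Si](C(C)C)(C(C)C)C(C)C)cc(OC(C)(C)C=C)c3C2=O)ccc1OC(C)(C)C=C | intermediate
18 | (3S)-3-[3-(tert-butyldimethylsilyloxy)-4-(2-methylbut-3-en-2-yloxy)phenyl]-5-hydroxy-6-(3-methylbut-2-enyl)-7-(triisopropylsilyloxy)chroman-4-one | CC(C)(C)[Si](C)(C)Oc1cc([C@H]2COc3cc(O[Si](C(C)C)(C(C)C)C(C)C)c(CC=C(C)C)c(O)c3C2=O)ccc1OC(C)(C)C=C | intermediate (not isolated)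
19 | (3S)-3-[3-(tert-butyldimethylsilyloxy)-4-hydroxy-5-(3-methylbut-2-enyl)phenyl]-5-hydroxy-6-(3-methylbut-2-enyl)-7-(triisopropylsilyloxy)chroman-4-one | Oc1c(O[Si](C)(C)C(C)(C)C)cc([C@H]2COc3cc(O[Si](C(C)C)(C(C)C)C(C)C)c(CC=C(C)C)c(O)c3C2=O)cc1CC=C(C)C | intermediate
20 | (3S)-3-[3-(tert-butyldimethylsilyloxy)-4-methoxy-5-(3-methylbut-2-enyl)phenyl]-5-hydroxy-6-(3-methylbut-2-enyl)-7-(triisopropylsilyloxy)chroman-4-one | COc1c(O[Si](C)(C)C(C)(C)C)cc([C@H]2COc3cc(O[Si](C(C)C)(C(C)C)C(C)C)c(CC=C(C)C)c(O)c3C2=O)cc1CC=C(C)C | intermediate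
21 | (3S)-5,7-dihydroxy-3-[3-hydroxy-4-methoxy-5-(3-methylbut-2-enyl)phenyl]-6-(3-methylbut-2-enyl)chroman-4-one (CNP0327275.1) | COc1c(O)cc([C@H]2COc3cc(O)c(CC=C(C)C)c(O)c3C2=O)cc1CC=C(C)C | target

**Step count**
Total: 15 steps. Longest linear sequence: 14 steps (steps 1–4 and 6–15, from compound 1); step 5 makes the ring B fragment.

**Steps most likely to fail**

Step 13 (twofold Claisen rearrangement). During the hours at 110 °C, thermal enolisation may erode the C3 configuration, or the tertiary allyl ethers may ionise and lose isoprene faster than they rearrange. The fallback is to rearrange before the stereocentre exists. It sets out from 14, which is heated in xylene at 140 °C to give 5,4'-dihydroxy-6,5'-diprenyl-7-(triisopropylsilyloxy)-3'-(tert-butyldimethylsilyloxy)isoflavone F1. Diazomethane then methylates O4' only, giving the 4'-methyl ether F2. The same ruthenium catalyst, now with HCO2H/Et3N 5:2 because no acid-labile ether remains, reduces this ortho-hydroxyaryl ketone system to the (3S,4S)-5-hydroxychroman-4-ol F3. MnO2 in CH2Cl2 oxidises the benzylic alcohol, and the route is rejoined at 20.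

Step 11 (transfer hydrogenation with dynamic kinetic resolution). Hydride transfer to the C4 carbonyl next to the bulky 5-ether may be slow, so that the reduction stalls at the racemic ketone or runs with poor cis and enantiofacial control. The fallback replaces catalytic control by resolution. It sets out from 14: conjugate reduction with LiBH(s-Bu)3 in THF at −78 °C gives racemic 15, which is now isolated. Preparative chiral SFC separates (S)-17 from the (R)-enantiomer F4, and F4 is racemised with Et3N in EtOAc and recycled. The route is rejoined at 17, and steps 11 and 12 are skipped.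

Step 6 (Suzuki coupling). The terminal alkyne C–H may enter the palladium cycle and give alkynylation or oligomers, or the aqueous base may strip the 7-silyl group. The fallback caps the alkyne carbon before the coupling. It sets out from 6: LiN(SiMe3)2 with Me3SiCl present (THF, −78 °C) gives the C-trimethylsilyl alkyne F5. Coupling of F5 with 8 under anhydrous conditions (Pd(dppf)Cl2, K3PO4, 1,4-dioxane) gives the silyl-capped isoflavone F6. AgNO3 (cat.) in acetone/water removes only the alkynyl silyl group, and the route is rejoined at 9.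

**Further compounds**
F1 | step 13 | 3-[3-(tert-butyldimethylsilyloxy)-4-hydroxy-5-(3-methylbut-2-enyl)phenyl]-5-hydroxy-6-(3-methylbut-2-enyl)-7-(triisopropylsilyloxy)-4H-chromen-4-one | Oc1c(O[Si](C)(C)C(C)(C)C)cc(-c2coc3cc(O[Si](C(C)C)(C(C)C)C(C)C)c(CC=C(C)C)c(O)c3c2=O)cc1CC=C(C)C
F2 | step 13 | 3-[3-(tert-butyldimethylsilyloxy)-4-methoxy-5-(3-methylbut-2-enyl)phenyl]-5-hydroxy-6-(3-methylbut-2-enyl)-7-(triisopropylsilyloxy)-4H-chromen-4-one | COc1c(O[Si](C)(C)C(C)(C)C)cc(-c2coc3cc(O[Si](C(C)C)(C(C)C)C(C)C)c(CC=C(C)C)c(O)c3c2=O)cc1CC=C(C)C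
F3 | step 13 | (3S,4S)-3-[3-(tert-butyldimethylsilyloxy)-4-methoxy-5-(3-methylbut-2-enyl)phenyl]-6-(3-methylbut-2-enyl)-7-(triisopropylsilyloxy)chroman-4,5-diol | COc1c(O[Si](C)(C)C(C)(C)C)cc([C@H]2COc3cc(O[Si](C(C)C)(C(C)C)C(C)C)c(CC=C(C)C)c(O)c3[C@H]2O)cc1CC=C(C)C
F4 | step 11 | (3R)-3-[3-(tert-butyldimethylsilyloxy)-4-(2-methylbut-3-en-2-yloxy)phenyl]-5-(2-methylbut-3-en-2-yloxy)-7-(triisopropylsilyloxy)chroman-4-one | CC(C)(C)[Si](C)(C)Oc1cc([C@@H]2COc3cc(O[Si](C(C)C)(C(C)C)C(C)C)cc(OC(C)(C)C=C)c3C2=O)ccc1OC(C)(C)C=C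
F5 | step 6 | 3-iodo-5-[2-methyl-4-(trimethylsilyl)but-3-yn-2-yloxy]-7-(triisopropylsilyloxy)-4H-chromen-4-one | O=c1c(I)coc2cc(O[Si](C(C)C)(C(C)C)C(C)C)cc(OC(C)(C)C#C[Si](C)(C)C)c12
F6 | step 6 | 2-hydroxy-5-{5-[2-methyl-4-(trimethylsilyl)but-3-yn-2-yloxy]-4-oxo-7-(triisopropylsilyloxy)-4H-chromen-3-yl}benzaldehyde | O=Cc1cc(-c2coc3cc(O[Si](C(C)C)(C(C)C)C(C)C)cc(OC(C)(C)C#C[Si](C)(C)C)c3c2=O)ccc1O
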